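Start with one division: incoming ligand charged over starting complex charged. Call it the exchange count. Each exchange spends one incoming ligand, so the count is the mean number of exchanges per starting complex once the incoming ligand has been consumed.

all flasks: starting complex 25 mM; leaving ligand 12.5 mM
- east: incoming ligand 54 mM; run made earlier
- south-west: incoming ligand 120 mM; run made earlier
- grey: incoming ligand 100 mM; time 40 h
- violet: incoming ligand 37.5 mM; time 40 h
- amber: incoming ligand 75.0 mM; time 40 h

| run | time / h | complex with one exchanged / % | complex with two exchanged / % |
|---|---|---|---|
| east | 2.50 | 17.6 | 27.7 |
| east | 8.00 | 19.2 | 27.7 |
| east | 15.0 | 18.1 | 29.5 |
| east | 20.0 | 16.4 | 30.4 |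
| east | 30.0 | 16.6 | 27.3 |
| east | 40.0 | 18.5 | 28.1 |
| south-west | 2.50 | 0.6 | 0 |
| south-west | 8.00 | 0.2 | 0.5 |
| south-west | 15.0 | 0.8 | 0 |
| south-west | 20.0 | 0.1 | 0 |
| south-west | 30.0 | 0 | 0.9 |
| south-west | 40.0 | 0 | 0 |

(standard deviation of a reading: 1 percentage point)

* which of these holds the largest part of the starting complex at the end of grey (complex with four exchanged / complex with two exchanged / complex with one exchanged / complex with three exchanged / starting complex)
* which of these holds the largest part of the starting complex at the end of violet (complex with four exchanged / complex with two exchanged / complex with one exchanged / complex with three exchanged / starting complex)
* which of these holds the largest part of the starting complex at the end of amber (complex with four exchanged / complex with two exchanged / complex with one exchanged / complex with three exchanged / starting complex)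
* how much complex with one exchanged is there at the end of violet, in percent of the starting complex charged

- a reading or a percentage of complex with two exchanged counts all its forms, free or not

Now set violet beside east, the flask that looks nearly the same. They differ in one charge, 37.5 mM of incoming ligand in violet against 54 mM in east, so reckon the counts:

east: 2.16
violet: 1.50
south-west: 4.80

Both east and violet lie under the 4 exchanges a starting complex can take , so incoming ligand is the limiting reagent in each, and each should stop partway up the ladder. East does stop: its readings show no trend from 2.50 h to 40.0 h against a scatter of 1 percentage point. South-west has a count above that limit, and its readings of complex with one exchanged and complex with two exchanged lie near zero.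

East gives more than a stopping point. Averaged over its readings, complex with two exchanged over complex with one exchanged reads 1.60. Assume, as my own reckoning, that this ratio grows in proportion to the count, and define the ladder slope as the ratio divided by the count:

ladder slope: 0.743
violet ratio, slope times count: 1.11

A ratio above one, taken from scattered readings through that assumption, puts complex with two exchanged ahead of complex with one exchanged in violet. The slope gives this order, not an amount.

The forecast names complex with four exchanged for grey, complex with three exchanged for amber and complex with one exchanged for violet, with 27 %: “a broad spread, with one-exchanged near 27%, narrowly ahead of two-exchanged”. On the order of these two complexes in violet my reckoning differs from it.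

Violet gives 26.1 % of complex with one exchanged, and complex with two exchanged leads there with 30.2 %, its idle adduct counted in; grey ends led by complex with four exchanged, and amber by complex with four exchanged too.

    starting complex + complex with two exchanged ⇌ idle adduct, settled at all times (K = 77.0 L mol⁻¹)
    starting complex + incoming ligand → leaving ligand + complex with one exchanged (k = 0.230 L mol⁻¹ s⁻¹)
    complex with one exchanged + incoming ligand → leaving ligand + complex with two exchanged (k = 0.260 L mol⁻¹ s⁻¹)
    complex with two exchanged + incoming ligand → leaving ligand + complex with three exchanged (k = 0.250 L mol⁻¹ s⁻¹)
    complex with three exchanged + incoming ligand → leaving ligand + complex with four exchanged (k = 0.330 L mol⁻¹ s⁻¹)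

In violet 0 % of the incoming ligand is left, and the ratio of two-exchanged to one-exchanged stands at 1.16 against the 1.11 from the slope. Take the neighbour of violet with 62 mM of starting complex: its count is 0.605, so the slope gives a ratio of 0.450. That flask holds 13.4 % of complex with two exchanged, all its forms counted, and 30.6 % of complex with one exchanged, a ratio of 0.438.

The earlier runs and the new flask come from a simulation from invented constants, and the scatter is random.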